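## The problem

Bromoiesol B sulfate 18 is an achiral triaryl bis-ether: ring A (3,5-dibromo, hydrogen sulfate on C1) is joined through its C2 oxygen to C1 of ring B, which carries bromine on C3, C4 and C5 and, on C6, a second ether oxygen bearing ring C, a 4-bromo-2-iodophenyl group. With no stereocentre, the whole difficulty is regiochemical: seven halogens and four aryl C–O bonds must be placed on three benzene rings without ambiguity. Both diaryl ether bonds are flanked by ortho substituents, ring B has no activating group for an SNAr reaction, and its C–Br bonds would compete in a CuI-mediated Ullmann coupling or a Pd(OAc)2/phosphine etherification. The C–I bond on ring C is the weakest bond in the molecule and, once in place, excludes organolithium reagents, hydrogenation and low-valent metal catalysis. The aryl hydrogen sulfate is acid-labile and turns every intermediate that carries it into a salt, so it should be made last. Late electrophilic halogenation is excluded because each ring has more than one open position. The feature that opens the plan lies on ring C: its iodine on C2 sits beside C1, whose oxygen is bonded to C6 of ring B, so iodine and that ring B carbon stand in a 1,4 relationship across I–C2–C1–O. This is exactly the pattern left when an aryl group moves from trivalent iodine to the oxygen of an ortho-iodonio phenolate.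

## Retrosynthesis

**S–O bond.** The S–O bond of 18 is cut first, giving the phenol 17. Carrying a sulfate salt through any earlier step would expose it to acid and complicate purification. Phenol 17 has a single free hydroxyl, so the forward reaction only needs a mild O-sulfation that leaves seven carbon–halogen bonds alone.

**Ring A.** The C1–O bond of ring A in 17 is traced through the formate 16 to the formyl group of aldehyde 15, and the ether bond between ring A and ring B is then cut on the ring A side. This gives the phenol 13 and 3,5-dibromo-2-fluorobenzaldehyde 14. The cut is made on ring A because only ring A can carry an activating group ortho to the leaving group; ring B cannot. The formyl group activates the fluoride for SNAr and later becomes the oxygen that is sulfated. Ring A with both bromines comes from one purchased compound. The forward reactions ask a hindered, weakly nucleophilic phenoxide to displace a fluoride flanked by CHO and Br, and then ask the aryl group to migrate in preference to hydride in the peracid oxidation.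

**Ring C bromine and the ring B oxygen.** Phenol 13 is simplified by three functional-group changes: the O–CH3 bond back to the methyl ether 12, the C4–Br bond of ring C back through the diazonium salt 11 to the amine 10, and the amine back to the nitro compound 9. The nitro group is not a detour. Only electron-poor phenols give stable iodonium phenolates; an electron-rich 4-bromophenol would be oxidised by trivalent iodine. The nitro group sits on the carbon where the target has bromine. The order matters: the nitro group must be gone before the methyl ether is cleaved. Otherwise a free ring B phenoxide next to a nitro-activated aryl ether could pass ring C to the neighbouring oxygen by Smiles rearrangement. The forward steps need a nitro reduction that spares C–I and C–Br, a Sandmeyer bromination and a BBr3 demethylation that leaves the diaryl ether intact.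

**Key disconnection.** In 9 the bond between the ether oxygen and C6 of ring B is cut, and the ortho iodine of ring C is reconnected to that ring B carbon. This gives the zwitterion 8, in which trivalent iodine links the two rings. Cutting the same ether on its ring C side would call for SNAr chemistry and would still leave the iodine to be placed separately. The chosen cut forms the hindered C–O bond without metal catalysis and leaves the spent iodine at the position the target requires. The forward reaction is a thermal isomerisation of 8 to 9 in which ring B moves from iodine to oxygen.

**Zwitterion.** In 8 the bond between iodine and C2 of the nitrophenolate ring is cut, giving the aryl-λ3-iodane diacetate 6 and 4-nitrophenol 7. In 7 the para position is blocked and the two ortho positions are equivalent, so the site of C–I bond formation is fixed. This cut splits the precursor into two monocyclic pieces, one of them purchased. The forward condensation must proceed with a di-ortho-substituted aryl group on iodine.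

**Ring B iodide.** Diacetate 6 goes back to the aryl iodide 5 by cutting the two I–O bonds, 5 to the phenol 4 by cutting O–CH3, and 4 to 3,4,5-tribromophenol 3 by cutting C–I. Phenol 3 goes back through the diazonium salt 2 to 3,4,5-tribromoaniline 1, with C–O standing for C–N. Phenol 3 is symmetric, its para position is blocked and its two ortho positions are equivalent. One iodination therefore places iodine on the carbon flanked by oxygen and bromine, which is the ring B carbon that later bears the ring C oxygen. Methyl is chosen as the oxygen protecting group because it survives peracid, base, heat, iron/acetic acid and diazotisation and is removed by BBr3.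

## Roads not taken

Alternative 1: ring B by cycloaddition. Ring B would be built from 2,3,4-tribromothiophene 1,1-dioxide A1 and 2-[2,2-bis(trimethylsilyloxy)ethenyloxy]-1,5-dibromo-3-methoxybenzene A2, a bis(trimethylsilyl) ketene acetal that carries the protected ring A as its aryloxy group. A [4+2] cycloaddition, cheletropic loss of the SO2 bridge and elimination of silanol would give 2,3,4-tribromo-6-(2,4-dibromo-6-methoxyphenoxy)phenol A3.
- Merits: two C–C bonds form, ring B arrives with its three bromines and both oxygens in one operation, and the union with ring A is convergent. The free hydroxyl of A3 is the site for ring C, which could be attached by SNAr on 1-fluoro-2-iodo-4-nitrobenzene A4, followed by the same nitro-to-bromine exchange, demethylation and sulfation as in the chosen plan. Because A4 is a purchased arene with iodine already ortho to the leaving group, this join of rings B and C is as direct as the aryl shift of the chosen plan.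
- Weak points: A1 has a free α-position and should dimerise readily, and its preparation needs forcing oxidation of an electron-poor thiophene. A2 is moisture-sensitive. The regiochemistry of the cycloaddition (acetal carbon to the brominated terminus, aryloxy carbon to the CH terminus) rests on polarity arguments alone.
- Comparison: this road is more convergent and avoids the iodination and oxidation sequence on ring B. The chosen plan is longer and linear, but each of its steps belongs to a well-known reaction class and its regiochemistry is fixed by symmetry, not by a cycloaddition preference.

Alternative 2: sulfate first by Elbs oxidation. 2,4-Dibromophenol A5 would be oxidised with K2S2O8 in aqueous KOH at its free ortho carbon to give potassium 3,5-dibromo-2-hydroxyphenyl sulfate A6.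
- Merits: the sulfated oxygen is placed in one step from A5, a commodity phenol, with no protecting group. In step count for ring A this is clearly better than the SNAr, Baeyer–Villiger and sulfation sequence of the chosen plan.
- Weak points: ortho Elbs oxidation of a para-blocked, electron-poor phenol such as A5 is typically inefficient. The hindered hydroxyl of A6 must then be arylated by ring B, which has no SNAr activation, so ring B would have to be delivered as a diaryliodonium salt. Such a salt cannot be made from a fragment that already contains ring C, because the ring C iodide would compete in the oxidation to trivalent iodine. Ring C would therefore be attached after ring A, and the sulfate would have to survive heating, iron in acetic acid and a diazotisation in strong acid, conditions under which an aryl sulfate is expected to hydrolyse.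
- Comparison: the chosen plan spends three steps on ring A where this road spends one. Against that it keeps every intermediate neutral and sulfates at the very end.

Alternative 3: ring A by pyranone cycloaddition. 3,5-Dibromo-2H-pyran-2-one A7 and the aryloxyalkynyl pinacol boronate A8 of the ring B–ring C unit would undergo [4+2] cycloaddition and lose CO2 to give the ring A aryl pinacol boronate A9. Oxidation of the C–B bond and sulfation would finish the synthesis.
- Merits: the position of the future sulfate oxygen is fixed by boron, and C–B oxidation is cleaner than a Baeyer–Villiger reaction in which hydride migration can compete. In that respect this road is better than step 11 of the chosen plan.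
- Weak points: A8 is an aryl ynol ether. The usual access to such ethers goes through a dichlorovinyl ether and n-BuLi, which would exchange with the iodide and bromides of the ring B–ring C unit. The cycloaddition of A7 needs high temperature, at which an ynol ether may not survive, and its regiochemistry is not assured. The road also needs the phenol 13, so it does not address the bond between rings B and C or the iodine.
- Comparison: it would replace two steps of the chosen plan (10 and 11) with at least four. The chosen plan sets against it a purchased fluoroaldehyde and a two-step sequence.

Key step: step 6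

Assumption: the target is drawn as the free hydrogen sulfate, so the pyridinium salt formed in the last step is converted to the acid by brief cold contact with a sulfonic acid resin.

## Route

Step 1
Reactants: 1 3,4,5-tribromoaniline
Product: 3 3,4,5-tribromophenol, via 3,4,5-tribromobenzenediazonium hydrogen sulfate 2 (not isolated)
Conditions: NaNO2, H2SO4/AcOH, 0–5 °C; then added to aq. H2SO4, 100 °C
Reagents that add atoms: water, O
Why: Diazotisation of the aniline followed by thermal hydrolysis of the diazonium salt (phenol formation by dediazoniation) should exchange NH2 for OH without touching the three C–Br bonds; slow addition to boiling acid limits azo coupling.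

Step 2
Reactants: 3 3,4,5-tribromophenol
Product: 4 3,4,5-tribromo-2-iodophenol
Conditions: NIS (1.0 equiv), TsOH·H2O (cat.), MeCN, 0 °C → rt
Reagents that add atoms: N-iodosuccinimide, O=C1CCC(=O)N1I
Why: Electrophilic aromatic iodination of a phenol whose para position is blocked and whose two ortho positions are equivalent can give only one mono-iodide; the first iodine deactivates the ring and should slow a second substitution.

Step 3
Reactants: 4 3,4,5-tribromo-2-iodophenol
Product: 5 1,2,3-tribromo-4-iodo-5-methoxybenzene
Conditions: MeI, K2CO3, acetone, reflux
Reagents that add atoms: iodomethane, CI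
Why: Williamson O-methylation of an acidic halophenol; the methyl ether should withstand every step up to its planned cleavage with BBr3.

Step 4
Reactants: 5 1,2,3-tribromo-4-iodo-5-methoxybenzene
Product: 6 (2,3,4-tribromo-6-methoxyphenyl)-λ3-iodanediyl diacetate
Conditions: mCPBA, AcOH, 50 °C
Reagents that add atoms: acetic acid, CC(=O)O
Why: Peracid oxidation of an aryl iodide in acetic acid is the standard route to (diacetoxyiodo)arenes; the ortho methoxy oxygen should stabilise the trivalent iodine centre and the tribrominated ring resists ring oxidation.

Step 5
Reactants: 6 (2,3,4-tribromo-6-methoxyphenyl)-λ3-iodanediyl diacetate; 7 4-nitrophenol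
Product: 8 4-nitro-2-[(2,3,4-tribromo-6-methoxyphenyl)iodonio]phenolate
Conditions: KOH, MeOH, 0 °C → rt, dark
Reagents that add atoms: none
Why: Condensation of a (diacetoxyiodo)arene with a nitrophenolate (ligand exchange at iodine, then transfer of iodine from oxygen to the ortho carbon and proton loss) is the known route to aryliodonium phenolate zwitterions; the blocked para position and the two equivalent ortho positions of 7 fix the site, and the zwitterion should precipitate from methanol.

Step 6
Reactants: 8 4-nitro-2-[(2,3,4-tribromo-6-methoxyphenyl)iodonio]phenolate
Product: 9 1,2,3-tribromo-4-(2-iodo-4-nitrophenoxy)-5-methoxybenzene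
Conditions: DMF, 110 °C, dark, N2
Reagents that add atoms: none
Why: On heating, the phenolate oxygen of 8 should attack the ipso carbon of ring B, the aryl ligand on trivalent iodine, through a five-membered O–C1–C2–I–C(ipso) transition state; this is ligand coupling at iodine and it leaves monovalent iodine on C2 of ring C. The closest known reaction type is the thermal 1,4 aryl shift from iodine to oxygen in aryliodonium phenolates of nitrophenols and in iodonium ylides of cyclic 1,3-diones, which gives 2-iodoaryl aryl ethers. One C–O bond forms, no ring closes and no stereocentre arises. The step needs O-arylation to win over fragmentation to the iodoarene 5, and it needs attack at the ipso carbon only. The substrate secures the second point because ring B is the only aryl ligand that can move (the other carbon on iodine belongs to the phenolate ring itself) and only the phenolate oxygen can reach the ipso carbon. The three bromines make ring B electron-poor, which should lower the barrier to ipso attack, and the two ortho substituents (OMe and Br) favour ligand coupling by relieving crowding at iodine. The para nitro group keeps the phenolate ring from being oxidised. Exclusion of light suppresses the photochemical C–I homolysis known for these zwitterions.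

Step 7
Reactants: 9 1,2,3-tribromo-4-(2-iodo-4-nitrophenoxy)-5-methoxybenzene
Product: 10 3-iodo-4-(2,3,4-tribromo-6-methoxyphenoxy)aniline
Conditions: Fe powder, AcOH/EtOH, 70 °C
Reagents that add atoms: none
Why: Béchamp-type reduction with iron in acetic acid reduces nitroarenes by electron transfer and is known to leave aryl iodides and bromides intact, unlike catalytic hydrogenation.

Step 8
Reactants: 10 3-iodo-4-(2,3,4-tribromo-6-methoxyphenoxy)aniline
Product: 12 1,2,3-tribromo-4-(4-bromo-2-iodophenoxy)-5-methoxybenzene, via aryldiazonium bromide 11 (not isolated)
Conditions: NaNO2, 48% aq. HBr, MeCN, 0 °C; then CuBr, HBr, 60 °C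
Reagents that add atoms: hydrogen bromide, Br
Why: Sandmeyer bromination replaces the amino group by bromine at the carbon para to the ether oxygen; the aryl radical formed from the diazonium salt has no intramolecular trap and the existing C–I bond is not affected by CuBr at this temperature.

Step 9
Reactants: 12 1,2,3-tribromo-4-(4-bromo-2-iodophenoxy)-5-methoxybenzene
Product: 13 3,4,5-tribromo-2-(4-bromo-2-iodophenoxy)phenol
Conditions: BBr3, CH2Cl2, −78 °C → rt; then H2O
Reagents that add atoms: none
Why: Lewis acid cleavage of an aryl methyl ether by BBr3 proceeds by bromide attack on the methyl carbon and does not cleave diaryl ethers; with the nitro group already gone, the liberated phenol has no activated neighbour for a Smiles rearrangement.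

Step 10
Reactants: 13 3,4,5-tribromo-2-(4-bromo-2-iodophenoxy)phenol; 14 3,5-dibromo-2-fluorobenzaldehyde
Product: 15 3,5-dibromo-2-[3,4,5-tribromo-2-(4-bromo-2-iodophenoxy)phenoxy]benzaldehyde
Conditions: K2CO3, DMA, 90 °C
Reagents that add atoms: none
Why: Nucleophilic aromatic substitution (addition–elimination) of a fluoride activated by the ortho formyl group and two bromines; a copper-free medium (no CuBr carried over from step 8) and moderate temperature should keep the phenoxide from closing a dibenzodioxin onto the ring C iodide.

Step 11
Reactants: 15 3,5-dibromo-2-[3,4,5-tribromo-2-(4-bromo-2-iodophenoxy)phenoxy]benzaldehyde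
Product: 17 3,5-dibromo-2-[3,4,5-tribromo-2-(4-bromo-2-iodophenoxy)phenoxy]phenol, via ring A formate ester 16 (not isolated)
Conditions: mCPBA, CH2Cl2, rt → 40 °C; aq. Na2S2O3 wash; then K2CO3 (cat.), MeOH, rt
Reagents that add atoms: 3-chloroperoxybenzoic acid, OOC(=O)c1cccc(Cl)c1
Why: Baeyer–Villiger (Dakin-type) oxidation of an ortho-aryloxy benzaldehyde, in which the oxygen-substituted aryl group migrates to give the formate, followed by methanolysis; the thiosulfate wash returns any iodine oxidised by the peracid to the aryl iodide.

Step 12
Reactants: 17 3,5-dibromo-2-[3,4,5-tribromo-2-(4-bromo-2-iodophenoxy)phenoxy]phenol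
Product: 18 bromoiesol B sulfate, 3,5-dibromo-2-[3,4,5-tribromo-2-(4-bromo-2-iodophenoxy)phenoxy]phenyl hydrogen sulfate
Conditions: SO3·pyridine, pyridine, 50 °C; then Dowex 50W (H+ form), MeOH/H2O, 0 °C
Reagents that add atoms: sulfur trioxide pyridine complex, [O-]S(=O)(=O)[n+]1ccccc1
Why: O-Sulfation of a phenol with the SO3·pyridine complex is the standard mild route to aryl sulfate monoesters; the only free hydroxyl of 17 reacts, and cold, brief acid exchange should give the hydrogen sulfate without hydrolysis.

## Compound list

1 | 3,4,5-tribromoaniline | Nc1cc(Br)c(Br)c(Br)c1 | starting material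
2 | 3,4,5-tribromobenzenediazonium hydrogen sulfate | N#[N+]c1cc(Br)c(Br)c(Br)c1.OS(=O)(=O)[O-] | intermediate
3 | 3,4,5-tribromophenol | Oc1cc(Br)c(Br)c(Br)c1 | intermediate
4 | 3,4,5-tribromo-2-iodophenol | Oc1cc(Br)c(Br)c(Br)c1I | intermediate
5 | 1,2,3-tribromo-4-iodo-5-methoxybenzene | COc1cc(Br)c(Br)c(Br)c1I | intermediate
6 | (2,3,4-tribromo-6-methoxyphenyl)-λ3-iodanediyl diacetate | CC(=O)OI(OC(C)=O)c1c(OC)cc(Br)c(Br)c1Br | intermediate
7 | 4-nitrophenol | Oc1ccc([N+](=O)[O-])cc1 | starting material
8 | 4-nitro-2-[(2,3,4-tribromo-6-methoxyphenyl)iodonio]phenolate | [O-]c1ccc([N+](=O)[O-])cc1[I+]c1c(OC)cc(Br)c(Br)c1Br | intermediate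
9 | 1,2,3-tribromo-4-(2-iodo-4-nitrophenoxy)-5-methoxybenzene | COc1cc(Br)c(Br)c(Br)c1Oc1ccc([N+](=O)[O-])cc1I | intermediate
10 | 3-iodo-4-(2,3,4-tribromo-6-methoxyphenoxy)aniline | COc1cc(Br)c(Br)c(Br)c1Oc1ccc(N)cc1I | intermediate
11 | 3-iodo-4-(2,3,4-tribromo-6-methoxyphenoxy)benzenediazonium bromide | COc1cc(Br)c(Br)c(Br)c1Oc1ccc([N+]#N)cc1I.[Br-] | intermediate
12 | 1,2,3-tribromo-4-(4-bromo-2-iodophenoxy)-5-methoxybenzene | COc1cc(Br)c(Br)c(Br)c1Oc1ccc(Br)cc1I | intermediate
13 | 3,4,5-tribromo-2-(4-bromo-2-iodophenoxy)phenol | Oc1cc(Br)c(Br)c(Br)c1Oc1ccc(Br)cc1I | intermediate
14 | 3,5-dibromo-2-fluorobenzaldehyde | O=Cc1cc(Br)cc(Br)c1F | starting material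
15 | 3,5-dibromo-2-[3,4,5-tribromo-2-(4-bromo-2-iodophenoxy)phenoxy]benzaldehyde | O=Cc1cc(Br)cc(Br)c1Oc1cc(Br)c(Br)c(Br)c1Oc1ccc(Br)cc1I | intermediate
16 | 3,5-dibromo-2-[3,4,5-tribromo-2-(4-bromo-2-iodophenoxy)phenoxy]phenyl formate | O=COc1cc(Br)cc(Br)c1Oc1cc(Br)c(Br)c(Br)c1Oc1ccc(Br)cc1I | intermediate
17 | 3,5-dibromo-2-[3,4,5-tribromo-2-(4-bromo-2-iodophenoxy)phenoxy]phenol | Oc1cc(Br)cc(Br)c1Oc1cc(Br)c(Br)c(Br)c1Oc1ccc(Br)cc1I | intermediate
18 | bromoiesol B sulfate, 3,5-dibromo-2-[3,4,5-tribromo-2-(4-bromo-2-iodophenoxy)phenoxy]phenyl hydrogen sulfate | O=S(=O)(O)Oc1cc(Br)cc(Br)c1Oc1cc(Br)c(Br)c(Br)c1Oc1ccc(Br)cc1I | target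

## Step count and risks

Total: 12 steps. Longest linear sequence: 12 steps, from 1 to 18; 7 and 14 enter as purchased compounds.

**Step 6 (key step).** Fragmentation of the zwitterion at its other C–I bond, which returns the iodoarene 5 and leaves the nitrophenolate ring to be quenched by solvent, may outrun the aryl shift. The ipso attack may also be slowed by the two ortho substituents of ring B. Fallback: the same ether bond would be formed by intermolecular ligand coupling at trivalent iodine, setting out from 6 and 7 and coming back at 9. Diacetate 6 would be treated with 1,3,5-trimethoxybenzene and TsOH·H2O in MeCN to give (2,3,4-tribromo-6-methoxyphenyl)(2,4,6-trimethoxyphenyl)iodonium 4-methylbenzenesulfonate F1. Phenol 7 would be iodinated with N-iodosuccinimide to 2-iodo-4-nitrophenol F2, its two ortho positions being equivalent and its para position blocked. F1 and F2 would then be combined with tBuOK in THF; the electron-rich trimethoxyphenyl group stays on iodine and ring B is transferred to the phenolate oxygen, giving 9.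

**Step 5.** Ligand exchange at the crowded iodine centre may not be followed by the shift of iodine from oxygen to the ortho carbon, or the hindered diacetate may be consumed by methanolysis. Fallback, from 6 back to 8: the C–I bond would be made by boron-to-iodine exchange. Diacetate 6 would be treated with (2-hydroxy-5-nitrophenyl)boronic acid and BF3·OEt2 in CH2Cl2 to give (2-hydroxy-5-nitrophenyl)(2,3,4-tribromo-6-methoxyphenyl)iodonium tetrafluoroborate F3. Aqueous NaHCO3 would then deprotonate the hydroxyl and give 8.

**Step 11.** In the peracid adduct of 15, hydride may migrate in place of the electron-poor, dibrominated aryl group, which would lead to a carboxylic acid. The peracid may also oxidise the ring C iodine. Fallback, from 13 back to 17, replacing steps 10 and 11: ring A would be brought in with its oxygen already present. 2,4-Dibromo-6-methoxyaniline would be converted by diazotisation (NaNO2, aq. H2SO4) and KI into 1,5-dibromo-2-iodo-3-methoxybenzene F4. One-pot oxidation of F4 with mCPBA and TsOH·H2O, then arylation of 1,3,5-trimethoxybenzene, would give (2,4-dibromo-6-methoxyphenyl)(2,4,6-trimethoxyphenyl)iodonium 4-methylbenzenesulfonate F5. Phenol 13 would be arylated with F5 and K2CO3 in MeCN, without any metal, to 1,5-dibromo-3-methoxy-2-[3,4,5-tribromo-2-(4-bromo-2-iodophenoxy)phenoxy]benzene F6. BBr3 would then cleave the methyl ether of F6 to 17.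

**Step 2.** Iodination may go on to the second, equivalent ortho position, or may be sluggish on the ring deactivated by three bromines. Fallback, from 3 back to 5: the order would be reversed and the iodine placed by deprotonation. Phenol 3 would be methylated (MeI, K2CO3) to 1,2,3-tribromo-5-methoxybenzene F7. F7 would be magnesiated with TMPMgCl·LiCl in THF at −20 °C at one of its two equivalent C–H positions, between OMe and Br, and quenched with I2 to give 5. A single deprotonation cannot lead to a di-iodide.

## Further compounds

F1 | step 6 | (2,3,4-tribromo-6-methoxyphenyl)(2,4,6-trimethoxyphenyl)iodonium 4-methylbenzenesulfonate | COc1cc(OC)c([I+]c2c(OC)cc(Br)c(Br)c2Br)c(OC)c1.Cc1ccc(S(=O)(=O)[O-])cc1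
F2 | step 6 | 2-iodo-4-nitrophenol | Oc1ccc([N+](=O)[O-])cc1I
F3 | step 5 | (2-hydroxy-5-nitrophenyl)(2,3,4-tribromo-6-methoxyphenyl)iodonium tetrafluoroborate | Oc1ccc([N+](=O)[O-])cc1[I+]c1c(OC)cc(Br)c(Br)c1Br.F[B-](F)(F)F
F4 | step 11 | 1,5-dibromo-2-iodo-3-methoxybenzene | COc1cc(Br)cc(Br)c1I
F5 | step 11 | (2,4-dibromo-6-methoxyphenyl)(2,4,6-trimethoxyphenyl)iodonium 4-methylbenzenesulfonate | COc1cc(OC)c([I+]c2c(OC)cc(Br)cc2Br)c(OC)c1.Cc1ccc(S(=O)(=O)[O-])cc1
F6 | step 11 | 1,5-dibromo-3-methoxy-2-[3,4,5-tribromo-2-(4-bromo-2-iodophenoxy)phenoxy]benzene | COc1cc(Br)cc(Br)c1Oc1cc(Br)c(Br)c(Br)c1Oc1ccc(Br)cc1I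
F7 | step 2 | 1,2,3-tribromo-5-methoxybenzene | COc1cc(Br)c(Br)c(Br)c1
A1 | alternative 1 | 2,3,4-tribromothiophene 1,1-dioxide | O=S1(=O)C=C(Br)C(Br)=C1Br
A2 | alternative 1 | 2-[2,2-bis(trimethylsilyloxy)ethenyloxy]-1,5-dibromo-3-methoxybenzene | COc1cc(Br)cc(Br)c1OC=C(O[Si](C)(C)C)O[Si](C)(C)C
A3 | alternative 1 | 2,3,4-tribromo-6-(2,4-dibromo-6-methoxyphenoxy)phenol | COc1cc(Br)cc(Br)c1Oc1cc(Br)c(Br)c(Br)c1O
A4 | alternative 1 | 1-fluoro-2-iodo-4-nitrobenzene | O=[N+]([O-])c1ccc(F)c(I)c1
A5 | alternative 2 | 2,4-dibromophenol | Oc1ccc(Br)cc1Br
A6 | alternative 2 | potassium 3,5-dibromo-2-hydroxyphenyl sulfate | [K+].[O-]S(=O)(=O)Oc1cc(Br)cc(Br)c1O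
A7 | alternative 3 | 3,5-dibromo-2H-pyran-2-one | O=C1OC=C(Br)C=C1Br
A8 | alternative 3 | 2-{[3,4,5-tribromo-2-(4-bromo-2-iodophenoxy)phenoxy]ethynyl}-4,4,5,5-tetramethyl-1,3,2-dioxaborolane | CC1(C)OB(OC1(C)C)C#COc1cc(Br)c(Br)c(Br)c1Oc1ccc(Br)cc1I
A9 | alternative 3 | 2-{3,5-dibromo-2-[3,4,5-tribromo-2-(4-bromo-2-iodophenoxy)phenoxy]phenyl}-4,4,5,5-tetramethyl-1,3,2-dioxaborolane | CC1(C)OB(OC1(C)C)c1cc(Br)cc(Br)c1Oc1cc(Br)c(Br)c(Br)c1Oc1ccc(Br)cc1I
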